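**Retrosynthetic overview**
- The target is the mono-alcohol of the C2-symmetric (6R,6'R)-ε,ε-carotene-3,3'-dione. The last step reduces one of its two homotopic enone carbonyls under catalyst control, which breaks the symmetry and sets C3'.
- The dione comes from a two-directional double Wittig reaction (C11=C12 and C11'=C12') of two identical C15 3-oxo-ε phosphonium salts with the C10 trienedial.
- The C10 trienedial comes from furan (oxidative dearomatising ring opening to fumaraldehyde bis-acetal) plus two ethyl 1-propenyl ether units.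
- The C15 salt comes from (R)-α-ionone by allylic oxidation, chemoselective vinylation and PPh3·HBr.
- No ring is formed in the route: both six-membered rings, with C6 and C6' already R, are bought preformed in (R)-α-ionone.

Assumption: (R)-(+)-α-ionone of at least 98 % ee is purchased as such; the cheap racemate would need a resolution first.

**Step 1**
Reactants: 1 furan
Product: 3 (E)-1,1,4,4-tetramethoxybut-2-ene, via 2,5-dimethoxy-2,5-dihydrofuran 2 (not isolated)
Conditions: Br2 (1.0 equiv), MeOH, −45 → −10 °C, 3 h; then Na2CO3, rt; distil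
Reagents that add atoms: methanol, CO
Why: Clauson-Kaas oxidative 1,4-dimethoxylation destroys the furan aromaticity, and the HBr released opens the cyclic bis-acetal 2 by transacetalisation to the acyclic bis(dimethyl acetal), which settles as the more stable E alkene; no stereocentre is formed.

**Step 2**
Reactants: 3 (E)-1,1,4,4-tetramethoxybut-2-ene; 4 ethyl 1-propenyl ether (2.2 equiv)
Product: 6 (2E,4E,6E)-2,7-dimethylocta-2,4,6-trienedial, via hexaalkoxy adduct 5 (not isolated)
Conditions: BF3·OEt2 (0.5 mol %), neat, 0 → 25 °C; then AcOH/NaOAc/H2O, 95 °C; crystallise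
Reagents that add atoms: water, O
Why: Lewis-acid enol ether–acetal condensation (Müller–Cunradi–Pieroh, a Mukaiyama-type addition) at both acetal ends adds the two C3 units, and hot aqueous acid then hydrolyses the acetals and eliminates two MeOH to give the conjugated all-E dialdehyde under thermodynamic control.

**Step 3**
Reactants: 7 (R)-α-ionone
Product: 9 (R)-3-oxo-α-ionone, via allylic tert-butyl peroxide 8 (not isolated)
Conditions: t-BuOOH (70 % aq., 6 equiv), CuBr (2 mol %), MeCN, 50 °C
Reagents that add atoms: tert-butyl hydroperoxide, CC(C)(C)OO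
Why: Kharasch–Sosnovsky-type radical allylic oxidation: the tert-butylperoxyl radical abstracts the accessible secondary allylic H at C3, the mixed peroxide 8 collapses to the enone, and the hindered C6–H next to the gem-dimethyl group and the electron-poor side-chain enone is left alone, so the R centre is kept.

**Step 4**
Reactants: 9 (R)-3-oxo-α-ionone; 10 vinylmagnesium bromide (1.05 equiv)
Product: 12 (4R)-4-[(1E)-3-hydroxy-3-methylpenta-1,4-dien-1-yl]-3,5,5-trimethylcyclohex-2-en-1-one (both carbinol epimers), via magnesium alkoxide 11 (not isolated)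
Conditions: LaCl3·2LiCl (1.0 equiv), THF, −78 °C, 1 h; aq. NH4Cl
Reagents that add atoms: none
Why: Grignard 1,2-addition that discriminates the two ketones: the side-chain methyl ketone is far more accessible than the ring carbonyl, a neopentyl-flanked β,β-disubstituted enone (the same bias is seen in hydride, ketalisation and ylide reactions of such diketones), and the lanthanum salt suppresses enolisation so C6 is not epimerised; the new carbinol centre forms unselectively and is erased in step 5.

**Step 5**
Reactants: 12 (4R)-4-[(1E)-3-hydroxy-3-methylpenta-1,4-dien-1-yl]-3,5,5-trimethylcyclohex-2-en-1-one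
Product: 13 [(2E,4E)-3-methyl-5-[(1R)-2,6,6-trimethyl-4-oxocyclohex-2-en-1-yl]penta-2,4-dien-1-yl]triphenylphosphonium bromide
Conditions: PPh3·HBr (1.05 equiv), MeOH, 0 °C → rt; crystallise from EtOAc
Reagents that add atoms: triphenylphosphine hydrobromide, [Br-].c1ccc(cc1)[PH+](c1ccccc1)c1ccccc1
Why: Acid-induced allylic transposition (SN1'): ionisation of the tertiary bis-allylic alcohol gives a pentadienyl cation that PPh3 traps at the unhindered primary terminus, forming the E trisubstituted alkene of the usual C15 Wittig salt, while the ring enone is inert because its β-carbon is fully substituted.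

**Step 6**
Reactants: 13 C15 phosphonium bromide (2.1 equiv); 6 (2E,4E,6E)-2,7-dimethylocta-2,4,6-trienedial
Product: 16 (6R,6'R)-ε,ε-carotene-3,3'-dione, via C15 phosphorane 14 (not isolated), via C25 keto-aldehyde 15 (not isolated)
Conditions: 1,2-epoxybutane/EtOH (4:1), 65 °C, 20 h, Ar, dark; then heptane, reflux (Z → E); crystallise
Reagents that add atoms: none
Why: Two-directional double Wittig olefination: bromide opens the epoxide to an alkoxide that makes ylide 14 at low steady concentration without free strong base, so the base-labile C6–H is not epimerised, the aldehydes of 6 and then of 15 react while the hindered ring enones do not, and heating converts hindered Z isomers to the all-E, C2-symmetric dione.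

**Step 7**
Reactants: 16 (6R,6'R)-ε,ε-carotene-3,3'-dione
Product: 18 (3'R,6R,6'R)-3'-hydroxy-ε,ε-caroten-3-one, via catechol borate 17 (not isolated)
Conditions: (S)-2-methyl-CBS-oxazaborolidine (0.5 equiv), catecholborane (0.55 equiv, slow addition), CH2Cl2/toluene, −50 °C; pH 7 buffer; chromatography (16 recovered)
Reagents that add atoms: none
Why: Corey–Bakshi–Shibata reduction used as a symmetry-breaking step: the two enone carbonyls are homotopic through the C2 axis so reduction of either gives the same mono-alcohol, the (S)-oxazaborolidine (ring alkene side as the large group) is expected to deliver hydride to the face anti to the pseudo-axial C1' methyl and so give the (3'R) alcohol trans to the C6' side chain, and sub-stoichiometric borane holds the reaction at the mono-alcohol (statistical ceiling about 50 % per pass).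

**Compound list**
1 | furan | c1ccoc1 | starting material
2 | 2,5-dimethoxy-2,5-dihydrofuran (cis/trans; not isolated) | COC1C=CC(OC)O1 | intermediate
3 | (E)-1,1,4,4-tetramethoxybut-2-ene | COC(OC)/C=C/C(OC)OC | intermediate
4 | ethyl 1-propenyl ether (E/Z mixture) | CC=COCC | starting material
5 | (E)-1,8-diethoxy-1,3,6,8-tetramethoxy-2,7-dimethyloct-4-ene (diastereomer mixture; not isolated) | CCOC(OC)C(C)C(OC)/C=C/C(OC)C(C)C(OC)OCC | intermediate
6 | (2E,4E,6E)-2,7-dimethylocta-2,4,6-trienedial | O=C/C(C)=C/C=C/C=C(C)/C=O | intermediate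
7 | (R)-α-ionone, (3E)-4-[(1R)-2,6,6-trimethylcyclohex-2-en-1-yl]but-3-en-2-one | CC1=CCCC(C)(C)[C@H]1/C=C/C(C)=O | starting material
8 | (3E)-4-[(1R)-4-(tert-butylperoxy)-2,6,6-trimethylcyclohex-2-en-1-yl]but-3-en-2-one (peroxide epimers; not isolated) | CC1=CC(OOC(C)(C)C)CC(C)(C)[C@H]1/C=C/C(C)=O | intermediate
9 | (R)-3-oxo-α-ionone, (4R)-3,5,5-trimethyl-4-[(1E)-3-oxobut-1-en-1-yl]cyclohex-2-en-1-one | CC1=CC(=O)CC(C)(C)[C@H]1/C=C/C(C)=O | intermediate
10 | vinylmagnesium bromide | C=C[Mg]Br | starting material
11 | bromomagnesium alkoxide of 12 (not isolated) | CC1=CC(=O)CC(C)(C)[C@H]1/C=C/C(C)(O[Mg]Br)C=C | intermediate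
12 | (4R)-4-[(1E)-3-hydroxy-3-methylpenta-1,4-dien-1-yl]-3,5,5-trimethylcyclohex-2-en-1-one (carbinol epimers) | CC1=CC(=O)CC(C)(C)[C@H]1/C=C/C(C)(O)C=C | intermediate
13 | [(2E,4E)-3-methyl-5-[(1R)-2,6,6-trimethyl-4-oxocyclohex-2-en-1-yl]penta-2,4-dien-1-yl]triphenylphosphonium bromide | CC1=CC(=O)CC(C)(C)[C@H]1/C=C/C(C)=C/C[P+](c1ccccc1)(c1ccccc1)c1ccccc1.[Br-] | intermediate
14 | C15 phosphorane, ylide of 13 (not isolated) | CC1=CC(=O)CC(C)(C)[C@H]1/C=C/C(C)=C/C=P(c1ccccc1)(c1ccccc1)c1ccccc1 | intermediate
15 | (6R)-3-oxo-12'-apo-ε-caroten-12'-al, (2E,4E,6E,8E,10E,12E)-2,7,11-trimethyl-13-[(1R)-2,6,6-trimethyl-4-oxocyclohex-2-en-1-yl]trideca-2,4,6,8,10,12-hexaenal (not isolated) | CC1=CC(=O)CC(C)(C)[C@H]1/C=C/C(C)=C/C=C/C(C)=C/C=C/C=C(C)/C=O | intermediate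
16 | (6R,6'R)-ε,ε-carotene-3,3'-dione (all-E, C2-symmetric) | CC1=CC(=O)CC(C)(C)[C@H]1/C=C/C(C)=C/C=C/C(C)=C/C=C/C=C(C)/C=C/C=C(C)/C=C/[C@H]1C(C)=CC(=O)CC1(C)C | intermediate
17 | catechol borate of 18 at O3' (not isolated) | CC1=CC(=O)CC(C)(C)[C@H]1/C=C/C(C)=C/C=C/C(C)=C/C=C/C=C(C)/C=C/C=C(C)/C=C/[C@H]1C(C)=C[C@H](OB2Oc3ccccc3O2)CC1(C)C | intermediate
18 | (3'R,6R,6'R)-3'-hydroxy-ε,ε-caroten-3-one (all-E) | CC1=CC(=O)CC(C)(C)[C@H]1/C=C/C(C)=C/C=C/C(C)=C/C=C/C=C(C)/C=C/C=C(C)/C=C/[C@H]1C(C)=C[C@H](O)CC1(C)C | target

**Step count**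
Total: 7 steps (steps 1–2 furan branch, steps 3–5 ionone branch, steps 6–7 after convergence).
Longest linear sequence: 5 steps (7 → 9 → 12 → 13 → 16 → 18).

**Three steps most likely to fail**

Step 7 is the riskiest. The reduction may run past the mono-alcohol, and the facial selectivity rests on the conformational and catalyst arguments given above, which are untested on this substrate. The fallback sets out from 16 and comes back at 18. Both carbonyls are reduced with excess catecholborane and the same oxazaborolidine to (3R,3'R,6R,6'R)-ε,ε-carotene-3,3'-diol F1. Material carrying one wrong carbinol centre is a separable diastereomer, so the double reduction purges minor epimers. The symmetry is then broken by oxidation instead of reduction: a limited amount of activated MnO2 in CH2Cl2 at 0 °C oxidises one of the two homotopic allylic alcohols to give 18, with diol and dione recycled.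

Step 4 is next. The vinyl Grignard reagent may also attack the ring enone or enolise the diketone. The fallback sets out from 9 and comes back at 12; it masks the ring ketone by a temporary change of oxidation state.
- The more reactive side-chain ketone is first protected as (4R)-3,5,5-trimethyl-4-[(E)-2-(2-methyl-1,3-dioxolan-2-yl)ethenyl]cyclohex-2-en-1-one F2 (ethylene glycol, HC(OMe)3, cat. TsOH, rt).
- The ring ketone is reduced under Luche conditions (NaBH4, CeCl3, MeOH, −20 °C) to (4R)-3,5,5-trimethyl-4-[(E)-2-(2-methyl-1,3-dioxolan-2-yl)ethenyl]cyclohex-2-en-1-ol F3; the epimer ratio does not matter.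
- Aqueous oxalic acid in THF removes the ketal to give (3E)-4-[(1R)-4-hydroxy-2,6,6-trimethylcyclohex-2-en-1-yl]but-3-en-2-one F4.
- Excess vinylmagnesium bromide adds to the only remaining ketone to give (1E)-1-[(1R)-4-hydroxy-2,6,6-trimethylcyclohex-2-en-1-yl]-3-methylpenta-1,4-dien-3-ol F5.
- MnO2 oxidises the secondary ring allylic alcohol back to the enone, giving 12; the tertiary carbinol cannot be oxidised.

Step 6 is the third. The ylide or alkoxide may epimerise the doubly activated C6–H of the 3-oxo-ε ring, or the double olefination may be sluggish under neutral conditions. The fallback sets out from 13 and comes back at 16; it removes the enone before the olefination.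
- Luche reduction of 13 gives [(2E,4E)-5-[(1R)-4-hydroxy-2,6,6-trimethylcyclohex-2-en-1-yl]-3-methylpenta-2,4-dien-1-yl]triphenylphosphonium bromide F6.
- An ordinary double Wittig reaction with 6 (NaOMe, CH2Cl2/MeOH, 0 °C), now free of any base-labile enone, gives (6R,6'R)-ε,ε-carotene-3,3'-diol F7 as a mixture of carbinol epimers.
- Excess MnO2 oxidises both allylic alcohols to 16.

**Further compounds**
F1 | step 7 | (3R,3'R,6R,6'R)-ε,ε-carotene-3,3'-diol | CC1=C[C@H](O)CC(C)(C)[C@H]1/C=C/C(C)=C/C=C/C(C)=C/C=C/C=C(C)/C=C/C=C(C)/C=C/[C@H]1C(C)=C[C@H](O)CC1(C)C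
F2 | step 4 | (4R)-3,5,5-trimethyl-4-[(E)-2-(2-methyl-1,3-dioxolan-2-yl)ethenyl]cyclohex-2-en-1-one | CC1=CC(=O)CC(C)(C)[C@H]1/C=C/C1(C)OCCO1
F3 | step 4 | (4R)-3,5,5-trimethyl-4-[(E)-2-(2-methyl-1,3-dioxolan-2-yl)ethenyl]cyclohex-2-en-1-ol (carbinol epimers) | CC1=CC(O)CC(C)(C)[C@H]1/C=C/C1(C)OCCO1
F4 | step 4 | (3E)-4-[(1R)-4-hydroxy-2,6,6-trimethylcyclohex-2-en-1-yl]but-3-en-2-one (carbinol epimers) | CC1=CC(O)CC(C)(C)[C@H]1/C=C/C(C)=O
F5 | step 4 | (1E)-1-[(1R)-4-hydroxy-2,6,6-trimethylcyclohex-2-en-1-yl]-3-methylpenta-1,4-dien-3-ol (carbinol epimers) | CC1=CC(O)CC(C)(C)[C@H]1/C=C/C(C)(O)C=C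
F6 | step 6 | [(2E,4E)-5-[(1R)-4-hydroxy-2,6,6-trimethylcyclohex-2-en-1-yl]-3-methylpenta-2,4-dien-1-yl]triphenylphosphonium bromide (carbinol epimers) | CC1=CC(O)CC(C)(C)[C@H]1/C=C/C(C)=C/C[P+](c1ccccc1)(c1ccccc1)c1ccccc1.[Br-]
F7 | step 6 | (6R,6'R)-ε,ε-carotene-3,3'-diol (carbinol epimer mixture) | CC1=CC(O)CC(C)(C)[C@H]1/C=C/C(C)=C/C=C/C(C)=C/C=C/C=C(C)/C=C/C=C(C)/C=C/[C@H]1C(C)=CC(O)CC1(C)C
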